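Readings and results were generated by integration with made-up constants.

**Small charge.** A small charge of substrate and reagent, one to one, goes into the flask, so by the charge neither is the limiting reagent; I keep the books in fractions of that charge.

all flasks: substrate 0.13 M
- Wednesday's: reagent 0.13 M; the very flask that is asked about, followed so far
- flask: reagent 0.130 M; time 1.0 h

Wednesday's run (percent of the substrate charged)

| time / min | adduct / % | target / % |
|---|---|---|
| 8.00 | 34.5 | 1.1 |
| 10.0 | 37.3 | 1.6 |
| 12.0 | 39.9 | 2.9 |

(scatter of a reading: 0.5 percentage points)

* time up to 1.0 h at which adduct stands highest
* the amount of adduct, in percent of the substrate charged, at that time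



**The ledger.** I enter each unit of reagent as free (b), in adduct (x) or in target (p), with free substrate s equal to b. At 12.0 min of Wednesday's run the free entry reads 57 percentage points. If pairing runs as kf·s·b, the reciprocal of s climbs from one at rate 0.0624 /min. Wednesday's target gains 1.8 points between the first and last readings, a thin difference against the scatter, and from it the leak from adduct reads 0.0121 /min. I carry the keep ratio g, pairing constant over leak constant, 5.17. In this ledger adduct peaks where g·s·b equals x.

**Closing books.** With target left out, the balance gives s = 0.354, and by then target holds 0.153. Entering that gives s = 0.320, so I commit to 0.569 h and 52.8% of adduct.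

**The result.** The forecast gives 0.7 h and 57%, and says: “The uncertainty is therefore wide”. The flask peaks at 0.479 h with 47.3% of adduct.

    substrate + adduct → side product (k = 0.0980 /M/min)
    2 substrate → homo dimer (k = 0.0280 /M/min)
    substrate + reagent ⇌ adduct (K = 240 /M, k = 0.570 /M/min)
    adduct → target (k = 0.00920 /min)

At that peak the flask holds 11.5% of the substrate charged as side product and 5.84% as homo dimer, entries my ledger lacked. With its simulated substrate and reagent, g·s·b over x comes to 1.03 there. In the neighbour charged with 0.052 M of reagent, counting reagent against the substrate charge, the same ratio is 0.492 at 1.00 h, and that flask's adduct has fallen from its best of 21.9% to 17.7%.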